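## Analysis of the target

The target 9 is 3,4,6-tribromoindole, a 1H-indole (pyrrole ring fused to a benzo ring across C3a–C7a) with bromine on C3 of the pyrrole ring and on C4 and C6 of the benzo ring. N1–H, C2–H, C5–H and C7–H are unsubstituted and there is no stereocenter, so the problem is purely one of regiochemistry. The C3–Br bond sits on the most nucleophilic carbon of indole and is the one electrophilic bromination makes unaided. C4 and C6, meta to each other on the benzo ring, are not reached selectively by electrophilic bromination of an indole, which after C3 attacks C2, C5 and C6 in mixtures and leaves C4 alone. The sensitive points are the C3–Br bond of an N–H indole, which gives up electrophilic bromine under acid, light or on silica gel, and the aryl bromides, which exclude zerovalent palladium, organolithium reagents and strong reductants late in the route. The difficulty is to place bromine on C6 without touching C2, C5 or C7 and without disturbing the halogens already present. The strategy rests on a steric feature: with bromine on C3 and C4 and a triisopropylsilyl group on N1, C6–H is the only ring C–H whose two neighbours, C5 and C7, both carry hydrogen. C2–H lies between N–Si and C3–Br, C5–H is ortho to C4–Br, and C7–H is next to C7a and covered by the isopropyl groups on N1.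

## Retrosynthetic reasoning

The first cut is the N1–H bond: 9 is traced back to 3,4,6-tribromo-1-(triisopropylsilyl)indole 8. The silyl group is needed earlier as the shield for C2–H and C7–H, and it keeps the N–H bond away from the boron reagent and the catalyst. Putting its removal last means the labile N–H 3-bromoindole exists only in the final step. The forward reaction is a fluoride cleavage of N–Si, which leaves aryl bromides alone.

The second cut, the key one, is the C6–Br bond of 8, leading to 3,4-dibromo-1-(triisopropylsilyl)indole 5. This bond is chosen because it is the only C–Br bond that neither a commercial indole nor electrophilic substitution can supply. In 5 the C6–H bond is sterically unique, so no directing group has to be introduced and removed. Forward, an iridium catalyst and bis(pinacolato)diboron 6 convert C6–H into the pinacol boronate 7, and a copper-mediated bromodeboronation in the same vessel exchanges boron for bromine at that carbon. The step must discriminate between four C–H bonds and must leave two C–Br bonds intact.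

The third cut is the C3–Br bond of 5, leading to 4-bromo-1-(triisopropylsilyl)indole 4. It is made by electrophilic bromination, which goes to C3 by the inherent polarity of the indole. It has to precede the borylation, because a free C3–H of an N-silyl indole is itself a favoured borylation site; the C3 bromine is thus both a target atom and a blocking group. It follows the silylation so that nitrogen and C2 are protected from the bromine donor.

The last cut is the N–Si bond of 4, leading to 4-bromoindole 1 and triisopropylsilyl chloride 2 through the sodium indolide 3. The C4 bromine, the position hardest to functionalise on an indole, is thereby bought with the starting material.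

## Alternatives that were turned down

Alternative 1: The pyrrole ring is opened at C2=C3. The forward key step is an intramolecular Wittig reaction of [2,4-dibromo-6-(formylamino)benzyl]triphenylphosphonium bromide A2. Base converts A2 into its ylide, which adds to the formamide carbonyl, closes the five-membered ring and expels the phosphine oxide to give 4,6-dibromoindole A1. Bromination of A1 at C3 would then give 9.
- For it: both benzo-ring bromines of A1 come from a benzene building block in which their positions are fixed by constitution, so there is no C–H selectivity question. No precious metal is needed, and the final C3 bromination of a free indole is textbook chemistry. On certainty of regiochemistry it is stronger than the chosen route.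
- Against it: A2 takes about four operations from a dibrominated benzene building block (benzylic bromination at a methyl group flanked by bromine and the nitrogen substituent, quaternisation, nitro reduction, formylation). A formamide is a poor carbonyl partner for a semi-stabilised ylide, so the closure of A2 to A1 needs forcing conditions. The sequence runs to about six steps.
- Comparison: the chosen route offers four steps from a commercial indole and builds no ring, in exchange for a steric selectivity argument in place of a constitutional guarantee.

Alternative 2: The benzo ring is opened at C5–C6 and built on a pyrrole. The forward key step heats 4-bromo-3-(1-bromovinyl)-2-(2,2-dibromovinyl)-1-tosylpyrrole A4. The triene of A4 (bromovinyl group, pyrrole C2=C3 bond, dibromovinyl group) undergoes 6π electrocyclisation, and loss of HBr across the new bond gives 3,4,6-tribromo-1-tosylindole A3. Removal of the tosyl group from A3 would give 9.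
- For it: all three bromines of A3 are placed by connectivity, and aromatisation by HBr loss needs no oxidant.
- Against it: A4 is a pyrrole with three different adjacent substituents, two of them sensitive bromoalkenes, and its assembly alone would exceed the length of the whole chosen route. The closure uses the aromatic C2=C3 bond of the pyrrole as the central alkene and must turn a bromine of the dibromomethylene terminus inward, so it needs high temperature. At that temperature the 1-bromovinyl group of A4 can lose HBr to an alkyne.
- Comparison: the regiochemical certainty of A3 is matched in the chosen route by buying the C4 bromine and by the steric uniqueness of C6. The chosen route is far shorter and its key step rests on a well-established reaction class.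

Alternative 3: The C4–Br bond is cut, with a formyl group on C3 as director. The forward key step treats 6-bromoindole-3-carbaldehyde A6 with Pd(OAc)2, glycine and N-bromosuccinimide. Glycine forms a transient imine with A6 that holds divalent palladium so that it cleaves the peri C4–H bond through a six-membered palladacycle. Oxidation by the bromine donor and C–Br reductive elimination give 4,6-dibromoindole-3-carbaldehyde A5. Two further steps would be needed to turn A5 into 9.
- For it: A6 is an available compound that already carries the C6 bromine. C4 is selected by chelate geometry, and no N-protection is needed. On protecting-group economy it is stronger than the chosen route.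
- Against it: the formyl group of A5 is not part of the target. A5 would have to be oxidised to 4,6-dibromoindole-3-carboxylic acid A7, and A7 would then be converted into 9 by decarboxylative bromination. That is two further steps on an electron-poor indole whose free C2–H and N–H compete for the electrophilic bromine source, both there and in the key step.
- Comparison: the step count is similar. In the chosen route every atom introduced on carbon stays in the target, and the only electrophilic bromination is the inherently selective one at C3.

Key step: step 3

Remark: the triisopropylsilyl group is kept on nitrogen throughout because its bulk shields C2–H and C7–H in the key step; indole numbering (N1, C2, C3, C3a, C4 to C7, C7a) is used, dtbpy is 4,4'-di-tert-butyl-2,2'-bipyridine and cod is 1,5-cyclooctadiene.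

## Route

Step 1
Reactants: 1 4-bromoindole; 2 triisopropylsilyl chloride
Product: 4 4-bromo-1-(triisopropylsilyl)indole, via sodium 4-bromoindol-1-ide 3 (not isolated)
Conditions: NaH, THF, 0 °C; then 2, 0 °C to rt
Reagents that add atoms: triisopropylsilyl chloride (compound 2), CC(C)[Si](Cl)(C(C)C)C(C)C
Why: N-Silylation of an indolide: NaH removes the N–H proton and the sodium salt 3 attacks the hindered silyl chloride at nitrogen; the aryl bromide is inert to NaH.

Step 2
Reactants: 4 4-bromo-1-(triisopropylsilyl)indole
Product: 5 3,4-dibromo-1-(triisopropylsilyl)indole
Conditions: NBS, THF, −78 °C to rt, dark
Reagents that add atoms: N-bromosuccinimide (NBS), O=C1CCC(=O)N1Br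
Why: Electrophilic aromatic bromination at C3, the most nucleophilic carbon of the indole; the silyl group blocks nitrogen and shields C2, and the low temperature should hold the reaction at monobromination despite the peri bromine on C4.

Step 3
Reactants: 5 3,4-dibromo-1-(triisopropylsilyl)indole; 6 bis(pinacolato)diboron
Product: 8 3,4,6-tribromo-1-(triisopropylsilyl)indole, via C6 pinacol boronate 7 (not isolated)
Conditions: [Ir(OMe)(cod)]2 (cat.), dtbpy (cat.), 6, THF, 80 °C; evaporate; then CuBr2 (3 equiv), MeOH/H2O/THF, 80 °C
Reagents that add atoms: CuBr2, [Cu+2].[Br-].[Br-] (bromine on C6); bis(pinacolato)diboron (compound 6), CC1(C)OB(OC1(C)C)B1OC(C)(C)C(C)(C)O1 (boron of intermediate 7 only, not retained in 8)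
Why: Iridium-catalysed aromatic C–H borylation followed by copper-mediated bromodeboronation, the one-pot meta-halogenation sequence known for 1,3-disubstituted arenes, whose borylation half is known at C6 of N-triisopropylsilyl 3-substituted indoles. The monovalent iridium precatalyst, dtbpy and 6 form a trivalent iridium tris(boryl) complex, which cleaves the least hindered C–H bond through a pentavalent iridium hydride and releases boronate 7 by C–B reductive elimination. The step needs site selectivity among C2–H, C5–H, C6–H and C7–H, and the substrate secures it sterically: C2–H lies between the N-silyl group and the C3 bromine, C7–H is covered by the triisopropylsilyl group, C5–H is ortho to the C4 bromine, so only C6–H, flanked by two C–H carbons, is open to the crowded catalyst. Chemoselectivity is also needed: the catalyst does not insert into aryl C–Br bonds under these conditions, so both bromines of 5 should be retained. After removal of the volatiles, CuBr2 in aqueous methanol transmetalates the boronate to divalent copper, a second equivalent oxidises the aryl copper species to trivalent copper, and C–Br reductive elimination places bromine on the carbon that carried boron. No ring is closed and no stereocenter is formed.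

Step 4
Reactants: 8 3,4,6-tribromo-1-(triisopropylsilyl)indole
Product: 9 3,4,6-tribromoindole
Conditions: TBAF, wet THF, 0 °C
Reagents that add atoms: none
Why: Fluoride-induced N-desilylation: fluoride attacks silicon, the stabilised tribromoindolide leaves and is protonated by water; aryl and heteroaryl C–Br bonds are inert to fluoride at 0 °C.

## Compound list

1 | 4-bromoindole | Brc1cccc2[nH]ccc12 | starting material
2 | triisopropylsilyl chloride | CC(C)[Si](Cl)(C(C)C)C(C)C | starting material
3 | sodium 4-bromoindol-1-ide | [Na+].Brc1cccc2[n-]ccc12 | intermediate
4 | 4-bromo-1-(triisopropylsilyl)indole | CC(C)[Si](C(C)C)(C(C)C)n1ccc2c(Br)cccc21 | intermediate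
5 | 3,4-dibromo-1-(triisopropylsilyl)indole | CC(C)[Si](C(C)C)(C(C)C)n1cc(Br)c2c(Br)cccc21 | intermediate
6 | bis(pinacolato)diboron | CC1(C)OB(OC1(C)C)B1OC(C)(C)C(C)(C)O1 | starting material
7 | 3,4-dibromo-6-(4,4,5,5-tetramethyl-1,3,2-dioxaborolan-2-yl)-1-(triisopropylsilyl)indole | CC(C)[Si](C(C)C)(C(C)C)n1cc(Br)c2c(Br)cc(cc21)B1OC(C)(C)C(C)(C)O1 | intermediate
8 | 3,4,6-tribromo-1-(triisopropylsilyl)indole | CC(C)[Si](C(C)C)(C(C)C)n1cc(Br)c2c(Br)cc(Br)cc21 | intermediate
9 | 3,4,6-tribromoindole | Brc1cc(Br)c2c(Br)c[nH]c2c1 | target

## Step count and least certain steps

Total step count: 4. Longest linear sequence: 4 steps, from 1 to 9.

Step 3 (key step). The borylation half is well supported. The copper half is the most likely point of failure.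
- The HBr set free in hot aqueous methanol may solvolyse the N–Si bond. The unprotected indole would then be open to oxidative bromination at C2 by CuBr2.
- Protodeboronation back to 5 and poor solubility of the lipophilic boronate are further concerns. THF is added as co-solvent for the latter.
- Unreacted 5 would be hard to separate from 8, since both are non-polar silyl indoles.
- Fallback: this replaces the hot copper oxidation by an isolated boronate and a room-temperature ipso-substitution. It sets out from 5. The borylation is run as before, but boronate 7 is isolated by chromatography, which also removes any 5. The pinacol ester is cleaved with NaIO4 and NH4OAc in aqueous acetone to [3,4-dibromo-1-(triisopropylsilyl)indol-6-yl]boronic acid F1. F1 is brominated at the boron-bearing carbon with 1,3-dibromo-5,5-dimethylhydantoin and catalytic NaOMe in acetonitrile at room temperature, a known base-catalysed halodeboronation of arylboronic acids. The route is rejoined at 8.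

Step 2. The peri bromine on C4 may slow attack at C3.
- Longer reaction times or warming could then bring bromination at C2, double bromination, or loss of the silyl group to adventitious HBr.
- Fallback: this reverses the order of bromination and silylation. It sets out from 1, whose free indole is far more nucleophilic at C3. NBS in DMF at 0 °C should give 3,4-dibromoindole F2, which is used without storage. F2 is deprotonated with NaH in THF to sodium 3,4-dibromoindol-1-ide F3 and silylated with 2. The route is rejoined at 5.

Step 4. The fluoride cleavage itself is reliable.
- The likely loss is erosion of the C3 bromine once N–H is free. Such 3-bromoindoles pass on electrophilic bromine under traces of acid, on silica gel or in light.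
- Fallback: this makes an electrophilic C3 bromination the last bond-forming event. It sets out from 8, and the crude product of the fluoride cleavage is not chromatographed. The portion that has lost the C3 bromine, 4,6-dibromoindole F4 (the same compound as A1), is converted by NBS in DMF at 0 °C, charged according to the content of F4 so that C2 is not attacked. The route is rejoined at 9.

## Further compounds

F1 | step 3 | [3,4-dibromo-1-(triisopropylsilyl)indol-6-yl]boronic acid | CC(C)[Si](C(C)C)(C(C)C)n1cc(Br)c2c(Br)cc(cc21)B(O)O
F2 | step 2 | 3,4-dibromoindole | Brc1c[nH]c2cccc(Br)c12
F3 | step 2 | sodium 3,4-dibromoindol-1-ide | [Na+].Brc1c[n-]c2cccc(Br)c12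
F4 | step 4 | 4,6-dibromoindole | Brc1cc(Br)c2cc[nH]c2c1
A1 | alternative 1 | 4,6-dibromoindole | Brc1cc(Br)c2cc[nH]c2c1
A2 | alternative 1 | [2,4-dibromo-6-(formylamino)benzyl]triphenylphosphonium bromide | O=CNc1cc(Br)cc(Br)c1C[P+](c1ccccc1)(c1ccccc1)c1ccccc1.[Br-]
A3 | alternative 2 | 3,4,6-tribromo-1-tosylindole | Cc1ccc(cc1)S(=O)(=O)n1cc(Br)c2c(Br)cc(Br)cc21
A4 | alternative 2 | 4-bromo-3-(1-bromovinyl)-2-(2,2-dibromovinyl)-1-tosylpyrrole | Cc1ccc(cc1)S(=O)(=O)n1cc(Br)c(C(Br)=C)c1C=C(Br)Br
A5 | alternative 3 | 4,6-dibromoindole-3-carbaldehyde | O=Cc1c[nH]c2cc(Br)cc(Br)c12
A6 | alternative 3 | 6-bromoindole-3-carbaldehyde | O=Cc1c[nH]c2cc(Br)ccc12
A7 | alternative 3 | 4,6-dibromoindole-3-carboxylic acid | O=C(O)c1c[nH]c2cc(Br)cc(Br)c12
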